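**Compound numbers used throughout:** 1 2,4,5-trimethoxytoluene; 4 ring B phenol; 5 trichloroethylene; 6 dichlorovinyl ether; 9 benzyl aryloxypropiolate; 10 4-methoxy-6-methyl-2-pyrone; 12 diaryl ether; 13 quinone; 14 hydroquinone acid; 15 depsidone; 16 3-methylbut-2-enoic acid; 18 pyranone-fused depsidone dimethyl ether; 19 deformyl target; 21 target. Numbers 2, 3, 7, 8, 11, 17 and 20 are intermediates that are not isolated.

## The problem

The target is an achiral tetracycle: a depsidone (two arenes joined by a diaryl ether oxygen and by an ester, closing a seven-membered dioxepinone) with a 2,2-dimethyl-2,3-dihydropyran-4-one fused to the second arene. Ring positions are labelled a1–a6 on ring A (a1 C–CH3, a2 CH, a3 C–OH, a4 C–CHO, a5 C–O ether, a6 C–C11, where C11 is the lactone carbonyl) and b1–b6 on ring B (b1 C–O ester, b2 C–CH3, b3 C–C=O of the pyranone, b4 C–O of the pyranone, b5 C–OH, b6 C–O ether). There is no stereocenter, so nothing can be relayed and every difficulty is one of regiochemistry and crowding. The ether bond a5–O–b6 carries four ortho substituents (a4, a6, b1, b5), the worst case for joining two arenes through oxygen. Ring B is hexasubstituted, with four contiguous oxygens (b1, b6, b5, b4) that end in four different roles. O(b1) and O(b5) are both ortho to the ether, and either could close a seven-membered lactone onto C11, so they must be told apart before lactonisation. The aryl lactone is opened by nucleophiles and strong base, the salicylaldehyde at a4 would not survive organolithium, oxidative or hydrogenation steps, and ring B intermediates at the hydroquinone level oxidise in air. The enabling feature is that a5 (oxygen) and a6 (carboxyl) are adjacent and together are the two carbons of a 3-aryloxypropiolate, while a4–a3–a2–a1, with oxygen on a3 and methyl on a1, is the diene of 4-methoxy-6-methyl-2-pyrone.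

## Retrosynthesis

**21 to 19.** The a4–CHO bond is cut first. The aldehyde is the group least tolerant of the earlier chemistry, and at this stage ring B has no free carbon, so only a2 and a4 can compete. Precursor 19 is the target less one carbon. The forward reaction must formylate ortho to the a3 phenol on the side of the ether oxygen; a titanium phenoxide-directed Rieche formylation is asked to do this.

**19 to 18.** The O–H bonds at O(a3) and O(b5) are traced to methyl ethers. Keeping a3 methylated until the pyranone is built denies ring A a free phenol during the acid annulation, and O(b5) must stay masked while the lactone closes. One reagent frees both. The forward step must cleave two aryl methyl ethers without opening the lactone or the pyranone.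

**18 to 15 and 16.** The b3–C(=O) and O(b4)–C(CH3)2 bonds are cut, removing one ring and five carbons. Carrying the ketone from the start is excluded, because n-BuLi is needed to make the alkynyl ether. In 15, b3 is the only unsubstituted carbon of ring B and lies ortho to the only free hydroxyl, so the annulation has one place to go.

**15 to 14.** The C11–O(b1) bond is cut. In 14 the two free hydroxyls of ring B sit at b1 and b4, para to each other, so only O(b1) can reach C11. Freeing all ring B oxygens at once would also expose O(b5) and allow two lactones; that route is avoided.

**14 to 13 to 12.** No skeletal bond is cut. The hydroquinone is traced through quinone 13 to the para-dimethoxy pair of 12. This redox relay picks O(b1) and O(b4) out of four ring B oxygens because they are the only para pair. A benzyl ester is preferred to a methyl ester: the hydrogenation that reduces the quinone also frees the acid, whereas a methyl benzoate flanked by two ortho substituents would resist saponification.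

**12 to 9 and 10.** The a4–a5 and a1–a6 bonds are cut, dissolving ring A into a commercial pyrone and a two-carbon unit. The neighbouring cuts at a5–O or O–b6 would require coupling two arenes at a tetra-ortho-substituted oxygen. Here the ether C–O bond already exists in 9, made on an sp carbon. The forward reaction must be regioselective (pyrone C3 to the oxygen-bearing alkyne carbon) and fast enough to outrun thermal decay of the alkynyl ether.

**9 to 6 to 4 and 5.** The C11–C(alkyne) bond is traced to a chloroformate and a lithium acetylide, and the O–C(sp) bond to phenol 4 and trichloroethylene 5. The precursor is a simple phenol; the forward steps are a base-mediated vinylation and an elimination, exchange and acylation sequence.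

**4 to 1.** The C–O bond at b6 is cut. Arene 1 has the hydrogen at this position flanked by two methoxy groups, which is what a directed lithiation needs.

## Roads not taken

**Alternative 1: carbonylative lactonisation.** Both bonds to C11 are cut (a6–C11 and C11–O(b1)), and C11 comes from CO. In the forward step the bromo phenol A2 is treated with Pd(OAc)2/Xantphos under CO. Zerovalent palladium inserts into the a6–Br bond, CO insertion gives an acylpalladium species, and the b1 phenol captures it to give A1, the di-O-methyl ether of the target.
- Merits: the last ring closes under neutral conditions with the aldehyde and the pyranone already in place, so there is no late formylation or annulation selectivity question, and A1 is two demethylations from the target.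
- Weak points: A2 already contains the tetra-ortho-substituted diaryl ether, so the hardest bond is deferred, not solved. The bromide is flanked by methyl and aryloxy and the phenol by methyl and aryloxy, so oxidative addition and seven-membered acyl transfer are both hindered, and hydrodebromination can compete.
- Comparison: in its endgame this road is better than the chosen one, because it has no regiochemical question at a4. The chosen plan sets against it that it never couples two hindered arenes through oxygen.

**Alternative 2: ring B chromanone from coenzyme Q0.** The b3–C(=O) and O(b4)–C bonds are cut. In the forward step A4, the hydroquinone of coenzyme Q0, condenses with 16 in P2O5/CH3SO3H by Friedel–Crafts acylation and oxa-Michael addition to give chromanone A3.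
- Merits: one step from a cheap quinol, with a single free CH and therefore no site question. This is better than step 8 of the chosen route, where the same reaction is run late on a depsidone that has a second arene.
- Weak points: the free phenol of A3 is O(b1), the ester oxygen. O(b6), which must become the ether, and O(b5) are both methyl ethers flanked by oxygens. The b6 methoxy is para to the ketone and might be cleaved selectively by a soft nucleophile, but the resulting 2,6-disubstituted phenol would still have to be arylated by a hindered ring A halide. It cannot be turned into an alkynyl ether either, since the ketone would not survive n-BuLi.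
- Comparison: this road is superior for ring B but does not address the ring junction. The chosen plan accepts a later annulation in exchange for a solved ether bond.

**Alternative 3: ring B from a squarate by cyclobutenone ring expansion.** The b1–b2 bond is cut and ring B is traced to a four-membered ring. Cyclobutenone A6 would come from diisopropyl squarate A7 by exchange of one isopropoxy group for phenol A8, then addition of a propenyl-metal reagent to the carbonyl vinylogous to the aryloxy group. Heating A6 at about 110–140 °C opens it to a dienylketene, 6π electrocyclisation forms b1–b2, and enolisation gives hydroquinone A5.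
- Merits: the ether oxygen is attached to an unhindered squarate carbon. Ring B arrives with O(b1) and O(b4) free and O(b5) as an isopropyl ether, the same differentiation that the chosen route reaches only through steps 5 and 6. In this respect the road is as good or better.
- Weak points: A8 is a hydrogen-bonded, ortho-substituted salicylate, and its exchange onto A7 is uncertain. The propenyl addition must choose between two carbonyls (electronically favoured, not guaranteed) and spare the ring A ester. A5 carries a methyl ester between two ortho substituents, which is harder to free before lactonisation than a benzyl ester.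
- Comparison: step counts are similar. The chosen plan sets against it commodity starting materials, a robust phenol–trichloroethylene ether formation, and a single cryogenic organometallic step on a substrate with no other electrophile.

Key step: step 4

Assumption: the two oxygens of quinone 13 are taken to come from water (loss of methanol), as is generally accepted for oxidative demethylation by tetravalent cerium. The transient stereocenters of 11 and 20 are racemic and are left unspecified in their SMILES.

## Route

Step 1
Reactants: 1 2,4,5-trimethoxytoluene
Product: 4 2,3,6-trimethoxy-5-methylphenol, via aryllithium 2 (not isolated), via dimethyl arylboronate 3 (not isolated)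
Conditions: n-BuLi, TMEDA, THF, 0 °C; B(OMe)3, −78 °C to rt; AcOH, 30% H2O2, 0 °C to rt
Reagents that add atoms: hydrogen peroxide (OO)
Why: Directed ortho-metalation removes the ring hydrogen between the two methoxy groups (the future b6) in preference to the benzylic hydrogens; borylation and boronate oxidation, with 1,2-shift of the aryl group from boron to oxygen, turn C–Li into C–OH.

Step 2
Reactants: 4 2,3,6-trimethoxy-5-methylphenol; 5 trichloroethylene
Product: 6 (E)-1,2-dichloroethenyl 2,3,6-trimethoxy-5-methylphenyl ether
Conditions: K2CO3, DMF, 70 °C
Reagents that add atoms: none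
Why: Known addition of a phenoxide to dichloroacetylene formed in situ from trichloroethylene and carbonate; anti addition gives the E isomer, and the reacting carbon is sp-hybridised, so the two ortho methoxy groups do not hinder C–O bond formation.

Step 3
Reactants: 6 (E)-1,2-dichloroethenyl 2,3,6-trimethoxy-5-methylphenyl ether
Product: 9 benzyl 3-(2,3,6-trimethoxy-5-methylphenoxy)prop-2-ynoate, via chloroethynyl aryl ether 7 (not isolated), via lithium aryloxyacetylide 8 (not isolated)
Conditions: n-BuLi (2.3 equiv), THF, −78 to −40 °C; then added to ClCO2Bn (excess), THF, −78 to 0 °C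
Reagents that add atoms: benzyl chloroformate (O=C(Cl)OCc1ccccc1)
Why: Known conversion of 1,2-dichlorovinyl ethers into lithium alkynyl ethers (deprotonation and loss of LiCl to the chloroalkyne, then chlorine–lithium exchange); acylation of the acetylide by inverse addition to excess chloroformate gives the alkynoate without a second addition.

Step 4
Reactants: 9 benzyl 3-(2,3,6-trimethoxy-5-methylphenoxy)prop-2-ynoate; 10 4-methoxy-6-methyl-2H-pyran-2-one
Product: 12 benzyl 4-methoxy-6-methyl-2-(2,3,6-trimethoxy-5-methylphenoxy)benzoate, via bicyclic lactone adduct 11 (not isolated)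
Conditions: 10 (3 equiv), 1,2-dichlorobenzene, 170–180 °C, sealed tube, argon
Reagents that add atoms: none
Why: Thermal [4+2] cycloaddition of the pyrone diene (pyrone C3 to C6) to the alkyne gives the 2-oxabicyclo[2.2.2]octadienone 11, which loses CO2 by retro-[4+2] and aromatises irreversibly to ring A. The closest known reaction type is the Diels–Alder/retro-Diels–Alder benzannulation of 2-pyrones with acetylenic esters, which 4-alkoxy-6-methyl-2-pyrones undergo with propiolates and acetylenedicarboxylates on heating. Ring A is closed by an intermolecular cycloaddition that forms the a4–a5 and a1–a6 bonds together, suprafacially on both partners, with no tether or ring-size constraint. The two bridgehead stereocenters of 11 form as a racemate and vanish on CO2 loss, so no stereocontrol is needed. The selectivity required is regiochemical: pyrone C3 must bond to the oxygen-bearing alkyne carbon. Matched polarity at both ends should secure it: C3 is the nucleophilic terminus (β to the 4-methoxy donor) and meets the alkyne carbon β to the ester, while the electrophilic pyrone C6 meets the α carbon, which the aryloxy group makes nucleophilic. The ester therefore ends next to the methyl group (a6 beside a1) and the ether oxygen next to the unsubstituted a4. The aryl alkynyl ether has no hydrogen β to oxygen and no free ortho position, so retro-ene loss of a ketene and sigmatropic rearrangement, the usual thermal decay paths of ynol ethers, are closed.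

Step 5
Reactants: 12 benzyl 4-methoxy-6-methyl-2-(2,3,6-trimethoxy-5-methylphenoxy)benzoate
Product: 13 benzyl 4-methoxy-2-[(2-methoxy-5-methyl-3,6-dioxocyclohexa-1,4-dien-1-yl)oxy]-6-methylbenzoate
Conditions: (NH4)2Ce(NO3)6 (2.5 equiv), MeCN/H2O, 0 °C
Reagents that add atoms: water (O)
Why: Oxidative demethylation of a para-dimethoxyarene by tetravalent cerium, as in the standard preparation of 2,3-dimethoxy-5-methylbenzoquinone from the tetramethoxytoluene. The tetraoxygenated ring B is oxidised far more easily than the benzoate ring A, and only O(b1) and O(b4) are para to each other, so the b5 methoxy and the ether survive.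

Step 6
Reactants: 13 benzyl 4-methoxy-2-[(2-methoxy-5-methyl-3,6-dioxocyclohexa-1,4-dien-1-yl)oxy]-6-methylbenzoate
Product: 14 2-(3,6-dihydroxy-2-methoxy-5-methylphenoxy)-4-methoxy-6-methylbenzoic acid
Conditions: H2 (1 atm), 10% Pd/C, EtOAc, rt; filtered under argon and used directly
Reagents that add atoms: none
Why: Catalytic hydrogenation reduces the quinone to the hydroquinone and hydrogenolyses the benzyl ester in the same operation; aryl methyl ethers and the diaryl ether are inert.

Step 7
Reactants: 14 2-(3,6-dihydroxy-2-methoxy-5-methylphenoxy)-4-methoxy-6-methylbenzoic acid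
Product: 15 7-hydroxy-3,6-dimethoxy-1,9-dimethyl-11H-dibenzo[b,e][1,4]dioxepin-11-one
Conditions: DCC, THF (high dilution), 0 °C to rt, argon
Reagents that add atoms: none
Why: Carbodiimide lactonisation of a 2-(2-hydroxyaryloxy)benzoic acid (7-exo-trig acyl transfer), the standard closure of depsidones. O(b1) is the only hydroxyl that can reach C11, since O(b4) is para to it and O(b5) is still methylated, so the lactone regiochemistry is fixed by constitution.

Step 8
Reactants: 15 7-hydroxy-3,6-dimethoxy-1,9-dimethyl-11H-dibenzo[b,e][1,4]dioxepin-11-one; 16 3-methylbut-2-enoic acid
Product: 18 pyranone-fused depsidone dimethyl ether (methyl ethers on O(a3) and O(b5)), via ortho-hydroxyaryl enone 17 (not isolated)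
Conditions: 16 (1.5 equiv), P2O5/CH3SO3H (1:10 w/w), 60–70 °C
Reagents that add atoms: none
Why: Friedel–Crafts acylation by the mixed anhydride of 16, then 6-endo-trig oxa-Michael addition, the usual one-pot synthesis of 2,2-dimethylchroman-4-ones from phenols. b3 is the only unsubstituted carbon of ring B and is ortho to the only free hydroxyl, while ring A has no free hydroxyl and cannot close a pyranone.

Step 9
Reactants: 18 pyranone-fused depsidone dimethyl ether
Product: 19 deformyl target (free hydroxyls on a3 and b5)
Conditions: BBr3 (5 equiv), CH2Cl2, −78 to 0 °C; then H2O
Reagents that add atoms: none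
Why: Lewis acid cleavage of aryl methyl ethers (bromide attack on the O-methyl of the boron–ether complex); the lactone oxygen and the pyranone oxygen, both conjugated to carbonyl groups, are poorer donors than the two methoxy oxygens and should survive at low temperature.

Step 10
Reactants: 19 deformyl target
Product: 21 target depsidone aldehyde, via alpha-chloro ether 20 (not isolated)
Conditions: Cl2CHOCH3, TiCl4, CH2Cl2, 0 °C to rt; then 1 M HCl (aq)
Reagents that add atoms: dichloromethyl methyl ether (ClC(Cl)OC); water (O)
Why: Rieche formylation: the titanium phenoxide at O(a3) delivers the electrophile to an ortho carbon, and a4, flanked by the phenol and the ether oxygen, is the chelation site, as in the formylation of orsellinate esters between their two oxygens. Ring B has no free position, and hydrolysis of 20 on work-up gives the aldehyde.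

## Compound list

1 | 2,4,5-trimethoxytoluene | Cc1cc(OC)c(OC)cc1OC | starting material
2 | (2,3,6-trimethoxy-5-methylphenyl)lithium | [Li]c1c(OC)c(C)cc(OC)c1OC | intermediate
3 | dimethyl (2,3,6-trimethoxy-5-methylphenyl)boronate | COB(OC)c1c(OC)c(C)cc(OC)c1OC | intermediate
4 | 2,3,6-trimethoxy-5-methylphenol | Cc1cc(OC)c(OC)c(O)c1OC | intermediate
5 | trichloroethylene | ClC=C(Cl)Cl | starting material
6 | (E)-1,2-dichloroethenyl 2,3,6-trimethoxy-5-methylphenyl ether | Cl/C=C(/Cl)Oc1c(OC)c(C)cc(OC)c1OC | intermediate
7 | chloroethynyl 2,3,6-trimethoxy-5-methylphenyl ether | ClC#COc1c(OC)c(C)cc(OC)c1OC | intermediate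
8 | lithium (2,3,6-trimethoxy-5-methylphenoxy)acetylide | [Li]C#COc1c(OC)c(C)cc(OC)c1OC | intermediate
9 | benzyl 3-(2,3,6-trimethoxy-5-methylphenoxy)prop-2-ynoate | O=C(OCc1ccccc1)C#COc1c(OC)c(C)cc(OC)c1OC | intermediate
10 | 4-methoxy-6-methyl-2H-pyran-2-one | COC1=CC(=O)OC(C)=C1 | starting material
11 | benzyl 8-methoxy-1-methyl-3-oxo-5-(2,3,6-trimethoxy-5-methylphenoxy)-2-oxabicyclo[2.2.2]octa-5,7-diene-6-carboxylate (racemic) | COC1=CC2(C)OC(=O)C1C(Oc1c(OC)c(C)cc(OC)c1OC)=C2C(=O)OCc1ccccc1 | intermediate
12 | benzyl 4-methoxy-6-methyl-2-(2,3,6-trimethoxy-5-methylphenoxy)benzoate | COc1cc(C)c(C(=O)OCc2ccccc2)c(Oc2c(OC)c(C)cc(OC)c2OC)c1 | intermediate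
13 | benzyl 4-methoxy-2-[(2-methoxy-5-methyl-3,6-dioxocyclohexa-1,4-dien-1-yl)oxy]-6-methylbenzoate | COc1cc(C)c(C(=O)OCc2ccccc2)c(OC2=C(OC)C(=O)C=C(C)C2=O)c1 | intermediate
14 | 2-(3,6-dihydroxy-2-methoxy-5-methylphenoxy)-4-methoxy-6-methylbenzoic acid | COc1cc(C)c(C(=O)O)c(Oc2c(OC)c(O)cc(C)c2O)c1 | intermediate
15 | 7-hydroxy-3,6-dimethoxy-1,9-dimethyl-11H-dibenzo[b,e][1,4]dioxepin-11-one | COc1cc(C)c2C(=O)Oc3c(C)cc(O)c(OC)c3Oc2c1 | intermediate
16 | 3-methylbut-2-enoic acid | CC(C)=CC(=O)O | starting material
17 | 7-hydroxy-3,6-dimethoxy-1,9-dimethyl-8-(3-methylbut-2-enoyl)-11H-dibenzo[b,e][1,4]dioxepin-11-one | COc1cc(C)c2C(=O)Oc3c(C)c(C(=O)C=C(C)C)c(O)c(OC)c3Oc2c1 | intermediate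
18 | 3,6-dimethoxy-1,9-dimethyl depsidone (dibenzo[b,e][1,4]dioxepin-11-one numbering) with a 2,2-dimethyl-2,3-dihydropyran-4-one fused across C7–C8 (ring oxygen on C7, carbonyl on C8) | Cc1cc(OC)cc2c1C(=O)Oc1c(C)c3c(c(OC)c1O2)OC(C)(C)CC3=O | intermediate
19 | 3,6-dihydroxy-1,9-dimethyl depsidone with the same C7–C8 fused 2,2-dimethylpyranone | Cc1cc(O)cc2c1C(=O)Oc1c(C)c3c(c(O)c1O2)OC(C)(C)CC3=O | intermediate
20 | 4-[chloro(methoxy)methyl] derivative of 19 (racemic at the new carbon) | Cc1cc(O)c(C(Cl)OC)c2c1C(=O)Oc1c(C)c3c(c(O)c1O2)OC(C)(C)CC3=O | intermediate
21 | 4-formyl-3,6-dihydroxy-1,9-dimethyl depsidone with the C7–C8 fused 2,2-dimethylpyranone (CNP0271978.0) | Cc1cc(O)c(C=O)c2c1C(=O)Oc1c(C)c3c(c(O)c1O2)OC(C)(C)CC3=O | target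

## Step count and least certain steps

Total: 10 steps. Longest linear sequence: 10 steps, from 1 to 21; 5, 10 and 16 are bought.

**Step 4 (key step).** The aryloxy donor raises the alkyne LUMO, so cycloaddition may be slow, and thermal oligomerisation of the alkynyl ether could then outrun it; regioselectivity could also erode at the temperature needed. Fallback: phenol 4 is coupled with benzyl 2-bromo-4-methoxy-6-methylbenzoate F1 in an Ullmann diaryl ether synthesis (CuCl, 2,2,6,6-tetramethylheptane-3,5-dione, Cs2CO3, NMP, 120 °C). This is the hindered arene–oxygen coupling the plan sets out to avoid, but it is known chemistry, and it comes back to the route at 12.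

**Step 8.** Competing acylation of ring A at a2 or a4, or acid-induced opening of the lactone, could consume material before ring B is annulated. Fallback: O(b4) of 15 is acylated with 3-methylbut-2-enoyl chloride (Et3N, CH2Cl2) to give 3,6-dimethoxy-1,9-dimethyl-11-oxo-11H-dibenzo[b,e][1,4]dioxepin-7-yl 3-methylbut-2-enoate F2. A Fries rearrangement (TiCl4 in 1,2-dichloroethane, or irradiation) then moves the acyl group to b3, the only free ortho position. This comes back to the route at 17, which is closed to 18 with K2CO3 in acetone.

**Step 10.** Poor site selectivity between a4 and a2 is the likely failure, since both are ortho to the phenol. Fallback: 19 is brominated with NBS (MeCN, 0 °C) at the competing position to give the a2-bromide of 19 F3. Rieche formylation can then only reach a4 and gives the a2-bromo-a4-aldehyde F4. Hydrodebromination with Pd(PPh3)4 (zerovalent palladium) and HCO2Na in DMF comes back to the route at 21.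

**Step 7.** Intermolecular esterification through O(b4), N-acylurea formation at the hindered acid, or air oxidation of the hydroquinone back to the quinone could lower the return. Fallback: 14 is heated in Ac2O with NaOAc, which closes the lactone through the mixed anhydride and acetylates O(b4) at the same time, giving 3,6-dimethoxy-1,9-dimethyl-11-oxo-11H-dibenzo[b,e][1,4]dioxepin-7-yl acetate F5. The unhindered phenolic acetate is then removed with NH4OAc in aqueous MeOH, which comes back to the route at 15.

## Further compounds

F1 | step 4 | benzyl 2-bromo-4-methoxy-6-methylbenzoate | COc1cc(C)c(C(=O)OCc2ccccc2)c(Br)c1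
F2 | step 8 | 3,6-dimethoxy-1,9-dimethyl-11-oxo-11H-dibenzo[b,e][1,4]dioxepin-7-yl 3-methylbut-2-enoate | COc1cc(C)c2C(=O)Oc3c(C)cc(OC(=O)C=C(C)C)c(OC)c3Oc2c1
F3 | step 10 | a2-bromide of 19 | Cc1c(Br)c(O)cc2c1C(=O)Oc1c(C)c3c(c(O)c1O2)OC(C)(C)CC3=O
F4 | step 10 | a2-bromo-a4-aldehyde (2-bromo derivative of 21) | Cc1c(Br)c(O)c(C=O)c2c1C(=O)Oc1c(C)c3c(c(O)c1O2)OC(C)(C)CC3=O
F5 | step 7 | 3,6-dimethoxy-1,9-dimethyl-11-oxo-11H-dibenzo[b,e][1,4]dioxepin-7-yl acetate | COc1cc(C)c2C(=O)Oc3c(C)cc(OC(C)=O)c(OC)c3Oc2c1
A1 | alternative 1 | di-O-methyl ether of the target (methyl on O(a3) and O(b5)) | Cc1cc(OC)c(C=O)c2c1C(=O)Oc1c(C)c3c(c(OC)c1O2)OC(C)(C)CC3=O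
A2 | alternative 1 | 3-bromo-2-[(6-hydroxy-8-methoxy-2,2,5-trimethyl-4-oxochroman-7-yl)oxy]-6-methoxy-4-methylbenzaldehyde | Cc1cc(OC)c(C=O)c(Oc2c(O)c(C)c3c(c2OC)OC(C)(C)CC3=O)c1Br
A3 | alternative 2 | 6-hydroxy-7,8-dimethoxy-2,2,5-trimethylchroman-4-one | COc1c(OC)c2OC(C)(C)CC(=O)c2c(C)c1O
A4 | alternative 2 | 2,3-dimethoxy-5-methylbenzene-1,4-diol (hydroquinone of coenzyme Q0) | COc1c(OC)c(O)c(C)cc1O
A5 | alternative 3 | methyl 2-(3,6-dihydroxy-2-isopropoxy-5-methylphenoxy)-4-methoxy-6-methylbenzoate | COC(=O)c1c(C)cc(OC)cc1Oc1c(O)c(C)cc(O)c1OC(C)C
A6 | alternative 3 | methyl 2-({3-hydroxy-2-isopropoxy-4-oxo-3-[(E)-prop-1-en-1-yl]cyclobut-1-en-1-yl}oxy)-4-methoxy-6-methylbenzoate (racemic) | COC(=O)c1c(C)cc(OC)cc1OC1=C(OC(C)C)C(O)(/C=C/C)C1=O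
A7 | alternative 3 | diisopropyl squarate (3,4-diisopropoxycyclobut-3-ene-1,2-dione) | CC(C)OC1=C(OC(C)C)C(=O)C1=O
A8 | alternative 3 | methyl 2-hydroxy-4-methoxy-6-methylbenzoate | COC(=O)c1c(C)cc(OC)cc1O
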